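**Retrosynthetic overview**
Target ⇐ HF desilylation of a bis-silyl bicycle. Both rings come from one TMSOTf operation on an open chain: the C6 acetal and C12 tert-butyl ester close the γ-lactone first, then the C5 vinylsilane attacks the lactone oxocarbenium ion at C6 and closes the ten-membered ring (C5–C6 bond).
Open chain ⇐ indium Barbier union (C7–C8) of a C9-hydroxy lactol with a 2-(bromomethyl)-4,4-dimethoxybut-2-enoate, then silylation, C8 acylation and C14 oxidation.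
Lactol ⇐ cross-metathesis (C1=C10) of a vinylsilane diene with an enantioselective Morita–Baylis–Hillman adduct (C9), then ester reduction.
Vinylsilane with the C4=C5 geometry ⇐ copper-catalysed anti-carbomagnesiation of 3-(trimethylsilyl)prop-2-yn-1-ol.

Assumption: C1–C15 in the text are germacrane locants of the target (C6 lactone carbinol, C7 ring-fusion carbon, C8 acyloxy carbon, C9 carbinol, C10 bears C14, C4 bears C15, C11–C13 the α-methylene acid unit); CIP descriptors in names refer to each compound's own numbering.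

**Step 1**
Reactants: 1 3-(trimethylsilyl)prop-2-yn-1-ol; 2 but-3-en-1-ylmagnesium bromide
Product: 4 (2E)-2-(but-3-en-1-yl)-3-(trimethylsilyl)prop-2-en-1-ol, via magnesium chelate 3 (not isolated)
Conditions: 2 (2.5 equiv), CuI (10 mol %), THF, 0 °C to reflux; then aq NH4Cl
Reagents that add atoms: none
Why: Copper-catalysed anti-carbomagnesiation of a propargylic alkoxide (Duboudin–Jousseaume reaction) puts the butenyl group on the carbon next to CH2O and magnesium on the silyl-bearing carbon inside a five-membered chelate, so protonation leaves SiMe3 cis to the new chain, which is the later C4=C5 geometry.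

**Step 2**
Reactants: 4 (2E)-2-(but-3-en-1-yl)-3-(trimethylsilyl)prop-2-en-1-ol
Product: 5 tert-butyl{[(2E)-2-(but-3-en-1-yl)-3-(trimethylsilyl)prop-2-en-1-yl]oxy}diphenylsilane
Conditions: TBDPSCl, imidazole, CH2Cl2, rt
Reagents that add atoms: tert-butyl(chloro)diphenylsilane, CC(C)(C)[Si](Cl)(c1ccccc1)c1ccccc1
Why: Silyl ether formation at the primary allylic alcohol gives an acid-stable ether; no stereocentre is involved.

**Step 3**
Reactants: 6 2,2-dimethoxyacetaldehyde; 7 1,1,1,3,3,3-hexafluoropropan-2-yl prop-2-enoate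
Product: 8 1,1,1,3,3,3-hexafluoropropan-2-yl (3S)-3-hydroxy-4,4-dimethoxy-2-methylidenebutanoate
Conditions: β-isocupreidine (10 mol %), DMF, −55 °C
Reagents that add atoms: none
Why: Enantioselective Morita–Baylis–Hillman reaction under Hatakeyama conditions, in which the quinuclidine adds to the activated acrylate and the phenol of the catalyst hydrogen-bonds the aldolate so that one aldehyde face reacts and the (3S) carbinol, the later C9, is formed.

**Step 4**
Reactants: 5 tert-butyl{[(2E)-2-(but-3-en-1-yl)-3-(trimethylsilyl)prop-2-en-1-yl]oxy}diphenylsilane; 8 1,1,1,3,3,3-hexafluoropropan-2-yl (3S)-3-hydroxy-4,4-dimethoxy-2-methylidenebutanoate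
Product: 9 1,1,1,3,3,3-hexafluoropropan-2-yl (2E,6E)-6-{[(tert-butyldiphenylsilyl)oxy]methyl}-2-[(1S)-1-hydroxy-2,2-dimethoxyethyl]-7-(trimethylsilyl)hepta-2,6-dienoate
Conditions: second-generation Hoveyda–Grubbs catalyst RuCl2(H2IMes)(=CH-C6H4-2-Oi-Pr) (5 mol %), CH2Cl2, 40 °C
Reagents that add atoms: none
Why: Olefin cross-metathesis of the terminal alkene with the 2-substituted acrylate gives the thermodynamically preferred trisubstituted enoate with the ester trans to the chain (the C1=C10 geometry), while the hindered vinylsilane and the stereocentre are untouched.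

**Step 5**
Reactants: 9 1,1,1,3,3,3-hexafluoropropan-2-yl (2E,6E)-6-{[(tert-butyldiphenylsilyl)oxy]methyl}-2-[(1S)-1-hydroxy-2,2-dimethoxyethyl]-7-(trimethylsilyl)hepta-2,6-dienoate
Product: 10 (2S,3Z,7E)-7-{[(tert-butyldiphenylsilyl)oxy]methyl}-3-(hydroxymethyl)-1,1-dimethoxy-8-(trimethylsilyl)octa-3,7-dien-2-ol
Conditions: i-Bu2AlH (4 equiv), CH2Cl2, −78 °C; aq potassium sodium tartrate
Reagents that add atoms: none
Why: 1,2-Reduction of the activated enoate ester by the aluminium hydride gives the allylic alcohol and leaves acetal, silyl groups and alkenes intact; no stereocentre changes.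

**Step 6**
Reactants: 6 2,2-dimethoxyacetaldehyde; 11 tert-butyl prop-2-enoate
Product: 12 tert-butyl 3-hydroxy-4,4-dimethoxy-2-methylidenebutanoate (racemic)
Conditions: DABCO (0.5 equiv), 1,4-dioxane–H2O (1:1), rt
Reagents that add atoms: none
Why: Morita–Baylis–Hillman reaction of the activated aldehyde; the racemic carbinol centre is removed in the next step.

**Step 7**
Reactants: 12 tert-butyl 3-hydroxy-4,4-dimethoxy-2-methylidenebutanoate (racemic)
Product: 13 tert-butyl (2Z)-2-(bromomethyl)-4,4-dimethoxybut-2-enoate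
Conditions: NBS, Me2S, CH2Cl2, 0 °C to rt
Reagents that add atoms: N-bromosuccinimide, O=C1CCC(=O)N1Br
Why: Corey–Kim-type activation of the hydroxyl as an alkoxysulfonium ion followed by SN2′ attack of bromide gives the rearranged primary allylic bromide as the thermodynamically preferred Z isomer.

**Step 8**
Reactants: 10 (2S,3Z,7E)-7-{[(tert-butyldiphenylsilyl)oxy]methyl}-3-(hydroxymethyl)-1,1-dimethoxy-8-(trimethylsilyl)octa-3,7-dien-2-ol; 13 tert-butyl (2Z)-2-(bromomethyl)-4,4-dimethoxybut-2-enoate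
Product: 16 tert-butyl (3R,4S,5S,6Z,10E)-10-{[(tert-butyldiphenylsilyl)oxy]methyl}-3-(dimethoxymethyl)-4,5-dihydroxy-6-(hydroxymethyl)-2-methylidene-11-(trimethylsilyl)undeca-6,10-dienoate, via lactol 14 (not isolated), via allylindium dibromide 15 (not isolated)
Conditions: Amberlyst-15, THF–H2O (4:1), rt; filter; then 13, In powder, rt
Reagents that add atoms: water, O
Why: Acetal hydrolysis gives the lactol, whose open hydroxy aldehyde undergoes an indium-mediated Barbier allylation at the γ-carbon of the allylindium, where chelation of indium by the free C9 hydroxyl sets C8 syn to C9 and the cyclic transition state of the Z reagent sets C7 syn to the new carbinol.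

**Step 9**
Reactants: 16 tert-butyl (3R,4S,5S,6Z,10E)-10-{[(tert-butyldiphenylsilyl)oxy]methyl}-3-(dimethoxymethyl)-4,5-dihydroxy-6-(hydroxymethyl)-2-methylidene-11-(trimethylsilyl)undeca-6,10-dienoate
Product: 17 tert-butyl (3R,4S,5S,6Z,10E)-5-[(tert-butyldimethylsilyl)oxy]-6-{[(tert-butyldimethylsilyl)oxy]methyl}-10-{[(tert-butyldiphenylsilyl)oxy]methyl}-3-(dimethoxymethyl)-4-hydroxy-2-methylidene-11-(trimethylsilyl)undeca-6,10-dienoate
Conditions: TBSCl (2.2 equiv), imidazole, DMF, 0 °C to rt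
Reagents that add atoms: tert-butyl(chloro)dimethylsilane, CC(C)(C)[Si](C)(C)Cl
Why: Silyl ether formation is fastest at the primary C14 hydroxyl and then at the allylic C9 hydroxyl, whereas the C8 hydroxyl next to the doubly branched C7 stays free; no stereocentre changes.

**Step 10**
Reactants: 17 tert-butyl (3R,4S,5S,6Z,10E)-5-[(tert-butyldimethylsilyl)oxy]-6-{[(tert-butyldimethylsilyl)oxy]methyl}-10-{[(tert-butyldiphenylsilyl)oxy]methyl}-3-(dimethoxymethyl)-4-hydroxy-2-methylidene-11-(trimethylsilyl)undeca-6,10-dienoate; 18 (2S)-2-methylbutanoic anhydride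
Product: 19 tert-butyl (3R,4S,5S,6Z,10E)-5-[(tert-butyldimethylsilyl)oxy]-6-{[(tert-butyldimethylsilyl)oxy]methyl}-10-{[(tert-butyldiphenylsilyl)oxy]methyl}-3-(dimethoxymethyl)-2-methylidene-4-{[(2S)-2-methylbutanoyl]oxy}-11-(trimethylsilyl)undeca-6,10-dienoate
Conditions: DMAP, Et3N, CH2Cl2, rt to 40 °C
Reagents that add atoms: none
Why: DMAP-catalysed acyl transfer (Steglich-type acylation) from the anhydride to the remaining C8 hydroxyl, which brings in the (S) centre of the side chain without enolisation.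

**Step 11**
Reactants: 19 tert-butyl (3R,4S,5S,6Z,10E)-5-[(tert-butyldimethylsilyl)oxy]-6-{[(tert-butyldimethylsilyl)oxy]methyl}-10-{[(tert-butyldiphenylsilyl)oxy]methyl}-3-(dimethoxymethyl)-2-methylidene-4-{[(2S)-2-methylbutanoyl]oxy}-11-(trimethylsilyl)undeca-6,10-dienoate
Product: 20 tert-butyl (3R,4S,5S,6Z,10E)-5-[(tert-butyldimethylsilyl)oxy]-10-{[(tert-butyldiphenylsilyl)oxy]methyl}-3-(dimethoxymethyl)-6-(hydroxymethyl)-2-methylidene-4-{[(2S)-2-methylbutanoyl]oxy}-11-(trimethylsilyl)undeca-6,10-dienoate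
Conditions: HF·pyridine, pyridine, THF, 0 °C
Reagents that add atoms: none
Why: Selective desilylation, because buffered HF cleaves the primary allylic TBS ether much faster than the secondary TBS ether, the TBDPS ether or the vinylsilane.

**Step 12**
Reactants: 20 tert-butyl (3R,4S,5S,6Z,10E)-5-[(tert-butyldimethylsilyl)oxy]-10-{[(tert-butyldiphenylsilyl)oxy]methyl}-3-(dimethoxymethyl)-6-(hydroxymethyl)-2-methylidene-4-{[(2S)-2-methylbutanoyl]oxy}-11-(trimethylsilyl)undeca-6,10-dienoate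
Product: 21 tert-butyl (3R,4S,5S,6E,10E)-5-[(tert-butyldimethylsilyl)oxy]-10-{[(tert-butyldiphenylsilyl)oxy]methyl}-3-(dimethoxymethyl)-6-formyl-2-methylidene-4-{[(2S)-2-methylbutanoyl]oxy}-11-(trimethylsilyl)undeca-6,10-dienoate
Conditions: MnO2, CH2Cl2, rt
Reagents that add atoms: none
Why: Allylic oxidation with MnO2 of the only free alcohol gives the enal, which also deactivates the C1=C10 alkene towards cations in the next step.

**Step 13**
Reactants: 21 tert-butyl (3R,4S,5S,6E,10E)-5-[(tert-butyldimethylsilyl)oxy]-10-{[(tert-butyldiphenylsilyl)oxy]methyl}-3-(dimethoxymethyl)-6-formyl-2-methylidene-4-{[(2S)-2-methylbutanoyl]oxy}-11-(trimethylsilyl)undeca-6,10-dienoate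
Product: 23 (3aS,4S,5S,6E,10E,11aR)-5-[(tert-butyldimethylsilyl)oxy]-10-{[(tert-butyldiphenylsilyl)oxy]methyl}-6-formyl-3-methylidene-2-oxo-2,3,3a,4,5,8,9,11a-octahydrocyclodeca[b]furan-4-yl (2S)-2-methylbutanoate, via methoxy lactone 22 (not isolated)
Conditions: TMSOTf (3 equiv), 2,6-di-tert-butyl-4-methylpyridine, CH2Cl2 (2 mM), −78 to −20 °C
Reagents that add atoms: none
Why: Proposed new method: TMSOTf ionises the dimethyl acetal, the tert-butyl ester carbonyl captures the oxocarbenium ion with loss of 2-methylpropene to close the γ-methoxy lactone, a second ionisation gives the lactone acyloxocarbenium ion, and the vinylsilane attacks it through its silicon-bearing carbon (ipso substitution via a tertiary β-silyl cation with retention of alkene geometry) on the face anti to the C8 branch of C7, which closes the ten-membered ring and sets C6 (R) trans to C7; this is a vinylsilane-terminated oxocarbenium (Prins-type) macrocyclisation whose closest known relatives are Overman's vinylsilane-terminated acetal cyclisations to five- to eight-membered rings, Lewis-acid additions of allyl- and vinylsilanes to γ-alkoxy-γ-lactones and Prins macrocyclisations.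

**Step 14**
Reactants: 23 (3aS,4S,5S,6E,10E,11aR)-5-[(tert-butyldimethylsilyl)oxy]-10-{[(tert-butyldiphenylsilyl)oxy]methyl}-6-formyl-3-methylidene-2-oxo-2,3,3a,4,5,8,9,11a-octahydrocyclodeca[b]furan-4-yl (2S)-2-methylbutanoate
Product: 24 (3aS,4S,5S,6E,10E,11aR)-6-formyl-5-hydroxy-10-(hydroxymethyl)-3-methylidene-2-oxo-2,3,3a,4,5,8,9,11a-octahydrocyclodeca[b]furan-4-yl (2S)-2-methylbutanoate
Conditions: HF·pyridine, THF, 0 °C to rt
Reagents that add atoms: none
Why: Fluoride-mediated global desilylation removes the TBS and TBDPS ethers under mildly acidic conditions that leave the α-methylene lactone, the enal and the ester untouched; no stereocentre changes.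

**Compound list**
1 | 3-(trimethylsilyl)prop-2-yn-1-ol | C[Si](C)(C)C#CCO | starting material
2 | but-3-en-1-ylmagnesium bromide | C=CCC[Mg]Br | starting material
3 | magnesium chelate 4-(but-3-en-1-yl)-3-(trimethylsilyl)-2,5-dihydro-1,2-oxamagnesole | C=CCCC1=C([Si](C)(C)C)[Mg]OC1 | intermediate
4 | (2E)-2-(but-3-en-1-yl)-3-(trimethylsilyl)prop-2-en-1-ol | C[Si](C)(C)/C=C(/CO)CCC=C | intermediate
5 | tert-butyl{[(2E)-2-(but-3-en-1-yl)-3-(trimethylsilyl)prop-2-en-1-yl]oxy}diphenylsilane | C[Si](C)(C)/C=C(/CO[Si](c1ccccc1)(c1ccccc1)C(C)(C)C)CCC=C | intermediate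
6 | 2,2-dimethoxyacetaldehyde | COC(OC)C=O | starting material
7 | 1,1,1,3,3,3-hexafluoropropan-2-yl prop-2-enoate | C=CC(=O)OC(C(F)(F)F)C(F)(F)F | starting material
8 | 1,1,1,3,3,3-hexafluoropropan-2-yl (3S)-3-hydroxy-4,4-dimethoxy-2-methylidenebutanoate | C=C(C(=O)OC(C(F)(F)F)C(F)(F)F)[C@H](O)C(OC)OC | intermediate
9 | 1,1,1,3,3,3-hexafluoropropan-2-yl (2E,6E)-6-{[(tert-butyldiphenylsilyl)oxy]methyl}-2-[(1S)-1-hydroxy-2,2-dimethoxyethyl]-7-(trimethylsilyl)hepta-2,6-dienoate | C[Si](C)(C)/C=C(/CO[Si](c1ccccc1)(c1ccccc1)C(C)(C)C)CC/C=C(/C(=O)OC(C(F)(F)F)C(F)(F)F)[C@H](O)C(OC)OC | intermediate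
10 | (2S,3Z,7E)-7-{[(tert-butyldiphenylsilyl)oxy]methyl}-3-(hydroxymethyl)-1,1-dimethoxy-8-(trimethylsilyl)octa-3,7-dien-2-ol | C[Si](C)(C)/C=C(/CO[Si](c1ccccc1)(c1ccccc1)C(C)(C)C)CC/C=C(/CO)[C@H](O)C(OC)OC | intermediate
11 | tert-butyl prop-2-enoate | C=CC(=O)OC(C)(C)C | starting material
12 | tert-butyl 3-hydroxy-4,4-dimethoxy-2-methylidenebutanoate (racemic) | C=C(C(=O)OC(C)(C)C)C(O)C(OC)OC | intermediate
13 | tert-butyl (2Z)-2-(bromomethyl)-4,4-dimethoxybut-2-enoate | BrC/C(C(=O)OC(C)(C)C)=C\C(OC)OC | intermediate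
14 | lactol (3S,4Z)-4-[(4E)-4-{[(tert-butyldiphenylsilyl)oxy]methyl}-5-(trimethylsilyl)pent-4-en-1-ylidene]oxolane-2,3-diol (both anomers) | C[Si](C)(C)/C=C(/CO[Si](c1ccccc1)(c1ccccc1)C(C)(C)C)CC/C=C2/COC(O)[C@H]2O | intermediate
15 | allylindium dibromide tert-butyl (2Z)-2-[(dibromoindiganyl)methyl]-4,4-dimethoxybut-2-enoate | Br[In](Br)C/C(C(=O)OC(C)(C)C)=C\C(OC)OC | intermediate
16 | tert-butyl (3R,4S,5S,6Z,10E)-10-{[(tert-butyldiphenylsilyl)oxy]methyl}-3-(dimethoxymethyl)-4,5-dihydroxy-6-(hydroxymethyl)-2-methylidene-11-(trimethylsilyl)undeca-6,10-dienoate | C[Si](C)(C)/C=C(/CO[Si](c1ccccc1)(c1ccccc1)C(C)(C)C)CC/C=C(/CO)[C@H](O)[C@@H](O)[C@@H](C(=C)C(=O)OC(C)(C)C)C(OC)OC | intermediate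
17 | tert-butyl (3R,4S,5S,6Z,10E)-5-[(tert-butyldimethylsilyl)oxy]-6-{[(tert-butyldimethylsilyl)oxy]methyl}-10-{[(tert-butyldiphenylsilyl)oxy]methyl}-3-(dimethoxymethyl)-4-hydroxy-2-methylidene-11-(trimethylsilyl)undeca-6,10-dienoate | C[Si](C)(C)/C=C(/CO[Si](c1ccccc1)(c1ccccc1)C(C)(C)C)CC/C=C(/CO[Si](C)(C)C(C)(C)C)[C@H](O[Si](C)(C)C(C)(C)C)[C@@H](O)[C@@H](C(=C)C(=O)OC(C)(C)C)C(OC)OC | intermediate
18 | (2S)-2-methylbutanoic anhydride | CC[C@H](C)C(=O)OC(=O)[C@@H](C)CC | starting material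
19 | tert-butyl (3R,4S,5S,6Z,10E)-5-[(tert-butyldimethylsilyl)oxy]-6-{[(tert-butyldimethylsilyl)oxy]methyl}-10-{[(tert-butyldiphenylsilyl)oxy]methyl}-3-(dimethoxymethyl)-2-methylidene-4-{[(2S)-2-methylbutanoyl]oxy}-11-(trimethylsilyl)undeca-6,10-dienoate | C[Si](C)(C)/C=C(/CO[Si](c1ccccc1)(c1ccccc1)C(C)(C)C)CC/C=C(/CO[Si](C)(C)C(C)(C)C)[C@H](O[Si](C)(C)C(C)(C)C)[C@@H](OC(=O)[C@@H](C)CC)[C@@H](C(=C)C(=O)OC(C)(C)C)C(OC)OC | intermediate
20 | tert-butyl (3R,4S,5S,6Z,10E)-5-[(tert-butyldimethylsilyl)oxy]-10-{[(tert-butyldiphenylsilyl)oxy]methyl}-3-(dimethoxymethyl)-6-(hydroxymethyl)-2-methylidene-4-{[(2S)-2-methylbutanoyl]oxy}-11-(trimethylsilyl)undeca-6,10-dienoate | C[Si](C)(C)/C=C(/CO[Si](c1ccccc1)(c1ccccc1)C(C)(C)C)CC/C=C(/CO)[C@H](O[Si](C)(C)C(C)(C)C)[C@@H](OC(=O)[C@@H](C)CC)[C@@H](C(=C)C(=O)OC(C)(C)C)C(OC)OC | intermediate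
21 | tert-butyl (3R,4S,5S,6E,10E)-5-[(tert-butyldimethylsilyl)oxy]-10-{[(tert-butyldiphenylsilyl)oxy]methyl}-3-(dimethoxymethyl)-6-formyl-2-methylidene-4-{[(2S)-2-methylbutanoyl]oxy}-11-(trimethylsilyl)undeca-6,10-dienoate | C[Si](C)(C)/C=C(/CO[Si](c1ccccc1)(c1ccccc1)C(C)(C)C)CC/C=C(/C=O)[C@H](O[Si](C)(C)C(C)(C)C)[C@@H](OC(=O)[C@@H](C)CC)[C@@H](C(=C)C(=O)OC(C)(C)C)C(OC)OC | intermediate
22 | methoxy lactone (1S,2S,3E,7E)-2-[(tert-butyldimethylsilyl)oxy]-7-{[(tert-butyldiphenylsilyl)oxy]methyl}-3-formyl-1-[(3R)-2-methoxy-4-methylidene-5-oxooxolan-3-yl]-8-(trimethylsilyl)octa-3,7-dien-1-yl (2S)-2-methylbutanoate (both epimers at the acetal carbon) | C[Si](C)(C)/C=C(/CO[Si](c1ccccc1)(c1ccccc1)C(C)(C)C)CC/C=C(/C=O)[C@H](O[Si](C)(C)C(C)(C)C)[C@@H](OC(=O)[C@@H](C)CC)[C@H]2C(=C)C(=O)OC2OC | intermediate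
23 | (3aS,4S,5S,6E,10E,11aR)-5-[(tert-butyldimethylsilyl)oxy]-10-{[(tert-butyldiphenylsilyl)oxy]methyl}-6-formyl-3-methylidene-2-oxo-2,3,3a,4,5,8,9,11a-octahydrocyclodeca[b]furan-4-yl (2S)-2-methylbutanoate | C=C1C(=O)O[C@@H]2/C=C(/CO[Si](c3ccccc3)(c3ccccc3)C(C)(C)C)CC/C=C(/C=O)[C@H](O[Si](C)(C)C(C)(C)C)[C@@H](OC(=O)[C@@H](C)CC)[C@@H]12 | intermediate
24 | (3aS,4S,5S,6E,10E,11aR)-6-formyl-5-hydroxy-10-(hydroxymethyl)-3-methylidene-2-oxo-2,3,3a,4,5,8,9,11a-octahydrocyclodeca[b]furan-4-yl (2S)-2-methylbutanoate | C=C1C(=O)O[C@@H]2/C=C(/CO)CC/C=C(/C=O)[C@H](O)[C@@H](OC(=O)[C@@H](C)CC)[C@@H]12 | target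

**Totals**
Total step count: 14. Longest linear sequence: 11 steps (1, 2, 4, 5, 8, 9, 10, 11, 12, 13, 14).

**Steps most likely to fail, with fallbacks**

Step 13 is the boldest step. The ten-membered closure must beat oligomerisation, loss of the C7 proton from the first oxocarbenium ion, and capture of the cation by the C9 silyl ether oxygen. The fallback sets out from 20 and closes the same C5–C6 bond with chromium chemistry. Iododesilylation with NIS in MeCN (retention) gives vinyl iodide F1. LiBF4 in wet MeCN unmasks aldehyde F2. A Nozaki–Hiyama–Kishi macrocyclisation (CrCl2, NiCl2 cat., DMSO, high dilution) gives ten-membered carbinol F3. TMSOTf with 2,6-lutidine then cleaves the tert-butyl ester and closes the lactone to hydroxymethyl lactone F4. MnO2 oxidation of F4 comes back to the route at 23.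

Step 8 may give a poor ratio at C7/C8 because the γ-substituent of the allylindium is an acetal and the aldehyde is masked as a lactol. The fallback sets out from 13 and uses a boron reagent with a closed chair transition state instead of the Barbier reaction. B2pin2, CuCl and LiOt-Bu convert 13 into allylboronate F5. Sc(OTf)3-catalysed allylboration of lactol 14, made from 10 as in step 8, delivers the syn adduct and comes back to the route at 16.

Step 9 relies on steric discrimination between the C9 and C8 hydroxyls. The fallback sets out from 16 and replaces it by ring-size control. t-Bu2Si(OTf)2 with 2,6-lutidine closes only the six-membered ring across O9 and O14, as in the 3′,5′-protection of ribonucleosides, to give silylene F6. Acylation with 18 and DMAP gives ester F7. Brief HF·pyridine at 0 °C removes the silylene to give diol F8. TEMPO with PhI(OAc)2 oxidises only the primary allylic alcohol to hydroxy enal F9. TBSOTf with 2,6-lutidine then silylates O9 and comes back to the route at 21.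

**Further compounds**
F1 | step 13 | tert-butyl (3R,4S,5S,6Z,10E)-5-[(tert-butyldimethylsilyl)oxy]-10-{[(tert-butyldiphenylsilyl)oxy]methyl}-3-(dimethoxymethyl)-6-(hydroxymethyl)-11-iodo-2-methylidene-4-{[(2S)-2-methylbutanoyl]oxy}undeca-6,10-dienoate | I/C=C(/CO[Si](c1ccccc1)(c1ccccc1)C(C)(C)C)CC/C=C(/CO)[C@H](O[Si](C)(C)C(C)(C)C)[C@@H](OC(=O)[C@@H](C)CC)[C@@H](C(=C)C(=O)OC(C)(C)C)C(OC)OC
F2 | step 13 | tert-butyl (3R,4S,5S,6Z,10E)-5-[(tert-butyldimethylsilyl)oxy]-10-{[(tert-butyldiphenylsilyl)oxy]methyl}-3-formyl-6-(hydroxymethyl)-11-iodo-2-methylidene-4-{[(2S)-2-methylbutanoyl]oxy}undeca-6,10-dienoate | I/C=C(/CO[Si](c1ccccc1)(c1ccccc1)C(C)(C)C)CC/C=C(/CO)[C@H](O[Si](C)(C)C(C)(C)C)[C@@H](OC(=O)[C@@H](C)CC)[C@@H](C(=C)C(=O)OC(C)(C)C)C=O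
F3 | step 13 | tert-butyl 2-[(1S,2R,3E,7Z,9S,10S)-9-[(tert-butyldimethylsilyl)oxy]-4-{[(tert-butyldiphenylsilyl)oxy]methyl}-2-hydroxy-8-(hydroxymethyl)-10-{[(2S)-2-methylbutanoyl]oxy}cyclodeca-3,7-dien-1-yl]prop-2-enoate | O[C@@H]1/C=C(/CO[Si](c2ccccc2)(c2ccccc2)C(C)(C)C)CC/C=C(/CO)[C@H](O[Si](C)(C)C(C)(C)C)[C@@H](OC(=O)[C@@H](C)CC)[C@H]1C(=C)C(=O)OC(C)(C)C
F4 | step 13 | (3aS,4S,5S,6Z,10E,11aR)-5-[(tert-butyldimethylsilyl)oxy]-10-{[(tert-butyldiphenylsilyl)oxy]methyl}-6-(hydroxymethyl)-3-methylidene-2-oxo-2,3,3a,4,5,8,9,11a-octahydrocyclodeca[b]furan-4-yl (2S)-2-methylbutanoate | C=C1C(=O)O[C@@H]2/C=C(/CO[Si](c3ccccc3)(c3ccccc3)C(C)(C)C)CC/C=C(/CO)[C@H](O[Si](C)(C)C(C)(C)C)[C@@H](OC(=O)[C@@H](C)CC)[C@@H]12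
F5 | step 8 | tert-butyl (2E)-4,4-dimethoxy-2-[(4,4,5,5-tetramethyl-1,3,2-dioxaborolan-2-yl)methyl]but-2-enoate | CC1(C)OB(C/C(C(=O)OC(C)(C)C)=C\C(OC)OC)OC1(C)C
F6 | step 9 | tert-butyl (3R,4S)-4-[(4S,5Z)-2,2-di-tert-butyl-5-[(4E)-4-{[(tert-butyldiphenylsilyl)oxy]methyl}-5-(trimethylsilyl)pent-4-en-1-ylidene]-1,3,2-dioxasilinan-4-yl]-3-(dimethoxymethyl)-4-hydroxy-2-methylidenebutanoate | C[Si](C)(C)/C=C(/CO[Si](c1ccccc1)(c1ccccc1)C(C)(C)C)CC/C=C2/CO[Si](C(C)(C)C)(C(C)(C)C)O[C@@H]2[C@@H](O)[C@@H](C(=C)C(=O)OC(C)(C)C)C(OC)OC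
F7 | step 9 | tert-butyl (3R,4S)-4-[(4S,5Z)-2,2-di-tert-butyl-5-[(4E)-4-{[(tert-butyldiphenylsilyl)oxy]methyl}-5-(trimethylsilyl)pent-4-en-1-ylidene]-1,3,2-dioxasilinan-4-yl]-3-(dimethoxymethyl)-2-methylidene-4-{[(2S)-2-methylbutanoyl]oxy}butanoate | C[Si](C)(C)/C=C(/CO[Si](c1ccccc1)(c1ccccc1)C(C)(C)C)CC/C=C2/CO[Si](C(C)(C)C)(C(C)(C)C)O[C@@H]2[C@@H](OC(=O)[C@@H](C)CC)[C@@H](C(=C)C(=O)OC(C)(C)C)C(OC)OC
F8 | step 9 | tert-butyl (3R,4S,5S,6Z,10E)-10-{[(tert-butyldiphenylsilyl)oxy]methyl}-3-(dimethoxymethyl)-5-hydroxy-6-(hydroxymethyl)-2-methylidene-4-{[(2S)-2-methylbutanoyl]oxy}-11-(trimethylsilyl)undeca-6,10-dienoate | C[Si](C)(C)/C=C(/CO[Si](c1ccccc1)(c1ccccc1)C(C)(C)C)CC/C=C(/CO)[C@H](O)[C@@H](OC(=O)[C@@H](C)CC)[C@@H](C(=C)C(=O)OC(C)(C)C)C(OC)OC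
F9 | step 9 | tert-butyl (3R,4S,5S,6E,10E)-10-{[(tert-butyldiphenylsilyl)oxy]methyl}-3-(dimethoxymethyl)-6-formyl-5-hydroxy-2-methylidene-4-{[(2S)-2-methylbutanoyl]oxy}-11-(trimethylsilyl)undeca-6,10-dienoate | C[Si](C)(C)/C=C(/CO[Si](c1ccccc1)(c1ccccc1)C(C)(C)C)CC/C=C(/C=O)[C@H](O)[C@@H](OC(=O)[C@@H](C)CC)[C@@H](C(=C)C(=O)OC(C)(C)C)C(OC)OC
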